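We decide to reckon this flask by one quantity: the material that the protic impurity leaves to the reversible steps.

    starting material ⇌ intermediate A (K1 = 0.374, k1 = 0.985 s⁻¹)
    starting material ⇌ intermediate B (K2 = 4.09, k2 = 0.0640 s⁻¹)
    intermediate A ⇌ target (K3 = 1.50, k3 = 0.0173 s⁻¹)
    starting material ⇌ target (k4 = 0.0588 s⁻¹)
    crystals ⇌ target, rate k5*(cs5 - [target]) while solid is left; crystals form when [target] > cs5 (cs5 = 17 mM, k5 = 1.11 s⁻¹)
    starting material + protic impurity → quenched substrate (k6 = 19.6 M⁻¹ s⁻¹)

starting material 0.050 M; protic impurity 0.0100 M; time 8.0 min

1. why nothing more happens at 8.0 min, or that something still does (it is still moving / all of the starting material has reacted / forward and back rates have come level)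
2. share of the starting material used up at 8.0 min
3. target at 8.0 min, in percent of the starting material charged
4. intermediate B at 8.0 min, in percent of the starting material charged

- what is said of target includes crystals
- crystals is a solid; its amount is given per volume of the solution
- what has gone from starting material into another species counts as reacted, even if it can come back
- the reaction counts as stopped when no species that holds the starting material changes by six tenths of a point or more over the second half of the time
- run time (flask): 8.0 min

**The pool.** Step 6 has no way back, and protic impurity is its limiting reagent. We therefore call the starting material charged minus the protic impurity charged the pool, 40.0 mM. This is what the reversible steps share out once the impurity has reacted.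

**First rung.** Starting material and intermediate A relax towards each other with a half-life of 0.192 s, faster than step 4 does. So [intermediate A] follows [starting material] from the first seconds.

**Second rung.** The rate of step 6 is proportional to [protic impurity]. With [protic impurity] held at its charge, as if it never ran down, step 6 is pseudo-first-order in starting material, with a constant of 0.196 s⁻¹. That gives starting material a half-life of 0.059 min, shorter than the forward half-lives by step 2 and step 4.

**Third rung.** Taken each by its own step alone, the remaining exchanges relax with half-lives of 0.0706 min, 0.145 min and, longest, 0.401 min. Even the longest fits 20.0 times into 8.0 min, so we expect forward and back rates to come level.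

**Our reckoning.** The equilibrium constants give starting material the share 0.166 of the pool, so [starting material] ends near 6.64 mM. Even at that level the impurity has a half-life of 5.33 s, far shorter than 8.0 min, so it should take its whole charge. Target ends near 3.72 mM, below the solubility of 17 mM. We reckon a conversion of 86.7%, target 7.45% and intermediate B 54.3%.

**The forecast.** It says forward and back rates have come level, with conversion 86.7%, target 7.45% and intermediate B 54.3%. Its ground is that “the system is fully equilibrated”.

**The simulation.** It gives forward and back rates have come level, with conversion 86.7%, target 7.45% and intermediate B 54.3%. In this flask protic impurity reads 0% of its own charge at 0.800 min, and quenched substrate reads 20.0% of the starting material charged at 8.00 min.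

**Neighbour flask.** With 0.025 M of protic impurity, or 0.500 equiv, the neighbour's pool is 25.0 mM, half of the starting material charged, against 40.0 mM in this flask. The same share then gives a conversion of 91.7%, target 4.66% and intermediate B 33.9%. Simulated, the neighbour holds 0% of the protic impurity's own charge and quenched substrate at 50.0% of the starting material charged at 8.00 min, with conversion 91.7%, target 4.66% and intermediate B 33.9%.

The constants belong to no real substance; no experiment stands behind them.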